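The constants come first, and I read them from the three runs, set out here beside the four new flasks.

| flask | substrate | reagent | catalyst | temperature | remark | time |
|---|---|---|---|---|---|---|
| Saturday's | 0.10 M | 0.15 M | 15 mM | 105 °C | run made earlier |  |
| Monday's | 0.10 M | 0.15 M | 7.5 mM | 116 °C | run made earlier |  |
| Sunday's | 0.10 M | 0.15 M | 30 mM | 105 °C | run made earlier |  |
| birch | 0.10 M | 0.150 M (fed, over 2.0 h) | 15 mM | 110 °C | all else is in the flask from the start; the feed brings no volume worth counting | 5.0 h |
| larch | 0.10 M (fed, over 2.0 h) | 0.150 M | 15 mM | 110 °C | all else is in the flask from the start; the feed brings no volume worth counting | 5.0 h |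
| oak | 0.10 M | 0.150 M | 15 mM | 110 °C | everything together at the start | 5.0 h |
| alder | 0.10 M (fed, over 2.0 h) | 0.150 M | 15 mM |  | the addition at 90 °C, then warmed to 110 °C; the feed brings no volume worth counting | 5.0 h |

- Saturday's (time / h: target / %, over-reaction product / %, substrate / %): 0.833: 11.7, 1.1, 72.9; 1.50: 24.2, 5.9, 56.3; 2.50: 33.6, 13.4, 39.2; 3.00: 37.8, 16.3, 32.1; 4.00: 42.4, 24.2, 22.6; 5.00: 44.3, 30.8, 15.2
- Monday's (time / h: target / %, over-reaction product / %, substrate / %): 0.333: 1.9, 0, 89.0; 0.500: 4.2, 0.7, 84.8; 0.833: 8.9, 2.3, 76.2; 1.33: 13.5, 7.2, 64.2; 2.50: 21.3, 19.6, 42.4; 4.00: 24.2, 35.7, 25.1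
- Sunday's (time / h: target / %, over-reaction product / %, substrate / %): 0.667: 23.0, 3.5, 60.3; 1.33: 41.7, 8.7, 36.6; 2.00: 52.0, 14.3, 22.5; 2.50: 55.0, 18.0, 14.8; 3.00: 58.0, 23.0, 11.0; 4.00: 60.1, 28.4, 6.0

(standard deviation of a reading: 0.5 percentage points)

- which flask leads in share of target in target plus over-reaction product ("all alike" within 1.5 percentage points) (birch / larch / oak / alder / all alike)
- share of target in target plus over-reaction product at the end, birch
- share of target in target plus over-reaction product at the end, larch
- share of target in target plus over-reaction product at the end, oak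
- share of target in target plus over-reaction product at the end, alder

- what was read earlier has a scatter of 0.5 percentage points, one standard deviation

Saturday's substrate keeps a fraction 15.2% at 5.00 h, so it loses 0.377 h⁻¹. Sunday's doubled catalyst gives 0.703 h⁻¹, so I scale this loss with catalyst. Between 1.50 h and 2.50 h Saturday's target loses 0.260 h⁻¹. If a target costs one reagent and an over-reaction product two, 67.9% of the reagent stands then, which makes 0.382 h⁻¹ at whole reagent.

I carry the race ratio, a selectivity factor: target's hourly loss at whole reagent over substrate's hourly loss. Saturday reads 1.01. Monday's readings, scaled to Saturday's catalyst, give a substrate loss of 0.691 h⁻¹ and a ratio of 1.25. Stepping between them to 110 °C gives a substrate loss of 0.496 h⁻¹ and a race ratio of 1.12.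

With ratio ρ held and x the fraction of substrate left, the share is (x^ρ − x)/((1 − ρ)(1 − x)), the gap in the balance ignored. Two extremes bracket a flask. Either the reagent stays whole, or it stands from the first moment at Saturday's end level, 29.4%, which gives ρ = 0.328. Oak leaves 8.36%, so my reckoning puts its share between 19.7% and 58.4%. If alder's cold hours count for nothing, it leaves 22.6%, and its bracket runs from 39.8% to 74.6%. Both ends stand higher than oak's , but alder's lower end lies below oak's upper end, so the two brackets overlap. I lean to alder over oak without having shown it, and I have bracketed neither birch nor larch. My brackets give ranges, not points.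

The forecast gives birch 55%, larch 54.5%, oak 52.5% and alder 57.5%, with alder leading: “it has less hot time and over-reaction has the higher Ea”.

The flasks give birch 55.5%, larch 55.1%, oak 52.3% and alder 59.1%, and alder leads.

    substrate + catalyst → catalyst + intermediate (k = 33.0 M⁻¹ h⁻¹, Ea = 66.0 kJ mol⁻¹)
    reagent + catalyst + intermediate → catalyst + target (k = 1070 M⁻² h⁻¹, Ea = 59.0 kJ mol⁻¹)
    reagent + target → over-reaction product (k = 3.78 M⁻¹ h⁻¹, Ea = 96.0 kJ mol⁻¹)
    (constants at 110 °C)

In alder, reagent goes into making target from intermediate 3.0 times as fast as into over-reaction product at 2.73 h, and that falls to 1.3 times at 5.00 h. Alder ends with 36% of its reagent, so the race ratio scaled by reagent left stands at 0.402. A neighbour of alder, charged with 0.025 M of substrate, ends with 80.8% of its reagent, which puts the scaled ratio higher, at 0.901, and its share is 45.0%.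

Readings and results come from a simulation from invented constants, noise included.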